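**Retrosynthetic overview**
1. Helenien ⇒ lutein + 2 palmitoyl chloride. Lutein ⇒ C15 + C10 + C15 by two Wittig olefinations (C11=C12 and C11'=C12') on 2,7-dimethylocta-2,4,6-trienedial.
2. Both C15 phosphonium salts ⇒ one (6R)-3-oxo-ε-ring ketone. Its unselective C3 reduction gives the 3,6-trans alcohol (3R,6R, the ε end) and the 3,6-cis alcohol (3S,6R), and both are used.
3. β ring ⇒ cis ε ring. A base-mediated C4=C5 → C5=C6 shift at the C25 apo-aldehyde stage erases C6 and leaves (3R).
4. C3 oxygen ⇒ allylic C–H oxidation after ring closure. Ring ⇒ acyclic pseudoionone by an enantioselective, proton-initiated C1–C6 cation–olefin cyclisation that ends with loss of H-4.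
5. Ring order: one cyclisation (step 1) builds the six-membered ring of both end groups as the ε ring. Half of the material is converted to the β ring in step 8.

**Assumptions and conventions**
- Positions are given in carotenoid numbering: C1 is the gem-dimethyl carbon, C3 the carbinol carbon, C5 the methyl-bearing ring carbon, and C6 the ring carbon that carries the chain.
- Commercial pseudoionone is a 5E/5Z mixture and is drawn as (3E,5E). The strong acid interconverts the two isomers through the protonated dienone, so both feed the same cyclisation.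
- The hand of the chiral acid that gives (R) is to be established on the first run.
- 2,7-Dimethylocta-2,4,6-trienedial, the industrial C10 carotenoid dialdehyde, is taken as purchasable.
- All polyene steps are run under N2 in dim light.

**Route**

Step 1
Reactants: 1 pseudoionone, (3E,5E)-6,10-dimethylundeca-3,5,9-trien-2-one
Product: 2 (R)-α-ionone, (3E)-4-[(1R)-2,6,6-trimethylcyclohex-2-en-1-yl]but-3-en-2-one
Conditions: imidodiphosphorimidate acid HN[P(=NSO2CF3)(O2C20H10Ar2)]2 (O2C20H10Ar2 = 3,3'-Ar2-1,1'-binaphthalene-2,2'-diolate, Ar = 3,5-(CF3)2C6H3), 5 mol % of the enantiomer that gives (R)-2, (CF3)3COH, 0 °C, stopped when 1 is consumed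
Reagents that add atoms: none
Why: Proposed new method: a confined, very strong chiral Brønsted acid protonates the terminal C9=C10 alkene of 1 (carotenoid C1=C2) while the chain lies in a chair-like fold inside the chiral anion pocket, the C5=C6 π bond closes onto the tertiary cation and sets C6 as R, and the bound anion removes H-4 from the C5 cation to give the non-conjugated ring alkene under kinetic control (the drift to β-ionone is held back by the low temperature and by stopping once 1 is consumed); the closest known reaction types are the H3PO4 cyclisation of pseudoionone to racemic α-ionone and imidodiphosphorimidate-catalysed enantioselective cation–olefin (polyene) cyclisations in fluorinated alcohols.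

Step 2
Reactants: 2 (R)-α-ionone
Product: 3 (R)-3-oxo-α-ionone, (4R)-3,5,5-trimethyl-4-[(1E)-3-oxobut-1-en-1-yl]cyclohex-2-en-1-one
Conditions: dirhodium tetrakis(caprolactamate) Rh2(C6H10NO)4 (1 mol %), t-BuOOH (70% in H2O, 5 equiv), 1,2-dichloroethane, 40 °C, no added base
Reagents that add atoms: tert-butyl hydroperoxide, CC(C)(C)OO
Why: Radical allylic C–H oxidation (abstraction by t-BuOO·, then collapse of the allylic peroxide to the enone) attacks C3, the only unhindered ring allylic CH2, because C6–H is shielded by the gem-dimethyl group and deactivated by the enone, and the base-free medium leaves the now acidic C6–H stereocentre untouched.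

Step 3
Reactants: 3 (R)-3-oxo-α-ionone
Product: 4 (4R)-4-[(1E)-3-hydroxy-3-methylpenta-1,4-dien-1-yl]-3,5,5-trimethylcyclohex-2-en-1-one (about 1:1 at carbinol carbon C9)
Conditions: CH2=CHMgBr (1.05 equiv), LaCl3·2LiCl (0.3 equiv), THF, −78 °C; then H2O
Reagents that add atoms: vinylmagnesium bromide, C=C[Mg]Br
Why: Chemoselective Grignard 1,2-addition works because the unhindered methyl ketone C9 reacts much faster than the ring carbonyl, which is flanked by a neopentyl CH2 and screened by the axial C1 methyl (the same bias lets borohydride reduce only C9 in 3-oxo-ionone-type diketones), the weakly basic lanthanum species suppresses enolisation at C6 so the R centre holds, and the unselective new C9 centre is erased in steps 5 and 6.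

Step 4
Reactants: 4 keto carbinol
Product: 5 trans diol (1R,4R)-4-[(1E)-3-hydroxy-3-methylpenta-1,4-dien-1-yl]-3,5,5-trimethylcyclohex-2-en-1-ol (3R,6R); 6 cis diol (1S,4R)-4-[(1E)-3-hydroxy-3-methylpenta-1,4-dien-1-yl]-3,5,5-trimethylcyclohex-2-en-1-ol (3S,6R); both are kept
Conditions: NaBH4 (1.0 equiv), CeCl3·7H2O (1.0 equiv), MeOH, −20 °C; SiO2 chromatography separates 5 from 6
Reagents that add atoms: none
Why: Luche 1,2-reduction of the ring enone shows little facial bias, so the fixed (6R) centre turns the two C3 epimers into separable diastereomers formed in comparable amounts, and both are wanted, since trans (3R,6R) carries the ε-end configuration and cis (3S,6R) carries the oxygen on the face that becomes (3R) of the β ring.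

Step 5
Reactants: 5 trans diol
Product: 7 [(2E,4E)-5-[(1R,4R)-4-hydroxy-2,6,6-trimethylcyclohex-2-en-1-yl]-3-methylpenta-2,4-dien-1-yl]triphenylphosphonium bromide
Conditions: Ph3P·HBr (1.0 equiv), CH2Cl2, 0 °C to rt; precipitated with Et2O and recrystallised
Reagents that add atoms: triphenylphosphine hydrobromide, [Br-].c1ccccc1[PH+](c1ccccc1)c1ccccc1
Why: In this SN1'-type allylic substitution (the standard vinyl-carbinol to Wittig-salt conversion) the tertiary bis-allylic C9 alcohol ionises to a pentadienyl cation far faster than the secondary ring allylic alcohol, PPh3 captures the unhindered terminus C11 to give the (E,E)-dienyl salt, and because the single equivalent of acid is consumed C3 and C6 stay intact.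

Step 6
Reactants: 6 cis diol
Product: 8 [(2E,4E)-5-[(1R,4S)-4-hydroxy-2,6,6-trimethylcyclohex-2-en-1-yl]-3-methylpenta-2,4-dien-1-yl]triphenylphosphonium bromide
Conditions: Ph3P·HBr (1.0 equiv), CH2Cl2, 0 °C to rt; precipitated with Et2O and recrystallised
Reagents that add atoms: triphenylphosphine hydrobromide, [Br-].c1ccccc1[PH+](c1ccccc1)c1ccccc1
Why: The same SN1'-type allylic substitution as in step 5 applies, with selective ionisation at the tertiary bis-allylic C9 and capture of C11 by PPh3, so the (3S,6R) centres are untouched.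

Step 7
Reactants: 8 cis C15 phosphonium bromide; 9 (2E,4E,6E)-2,7-dimethylocta-2,4,6-trienedial
Product: 11 (3S,6R)-3-hydroxy-12'-apo-ε-caroten-12'-al, via cis-C15 phosphorane 10 (not isolated)
Conditions: 9 (2.5 equiv), NaOMe (1.1 equiv), MeOH/CH2Cl2, −10 °C to rt, slow addition of 8; excess 9 recovered
Reagents that add atoms: none
Why: Wittig olefination of one aldehyde of the symmetrical dialdehyde (kept in excess and met by slowly generated ylide to hold back double condensation) forms C11=C12, any Z isomer at this bond relaxes to all-E on warming in step 8, and no stereocentre is involved.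

Step 8
Reactants: 11 (3S,6R)-3-hydroxy-12'-apo-ε-caroten-12'-al
Product: 12 (3R)-3-hydroxy-12'-apo-β-caroten-12'-al
Conditions: NaOMe (2 equiv), anhydrous MeOH/THF, 50 °C; AcOH quench; crystallisation
Reagents that add atoms: none
Why: In this base-mediated prototropic alkene shift C6–H is the vinylogous α-position of the hexaenal, so methoxide removes it and the extended enolate is reprotonated at C4 to bring the ring alkene into conjugation (the same thermodynamic drive as α-ionone to β-ionone and lutein to zeaxanthin), which erases C6 while the untouched C3 centre becomes (3R) only through a change of CIP priorities.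

Step 9
Reactants: 12 (3R)-3-hydroxy-12'-apo-β-caroten-12'-al; 7 trans C15 phosphonium bromide
Product: 14 lutein, (3R,3'R,6'R)-β,ε-carotene-3,3'-diol, via trans-C15 phosphorane 13 (not isolated)
Conditions: NaOMe (1.2 equiv), MeOH/CH2Cl2, 0 °C to rt; then reflux in EtOH (Z to all-E); crystallisation
Reagents that add atoms: none
Why: Wittig olefination forms C11'=C12' and completes the C40 chain, brief heating equilibrates the hindered Z isomer to all-E, methoxide at room temperature cannot deprotonate C6' because no carbonyl is conjugated to it so all three stereocentres persist, and crystallisation removes the diastereomers that arise from any minor enantiomer of either half.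

Step 10
Reactants: 14 lutein
Product: 15 helenien, (3R,3'R,6'R)-β,ε-carotene-3,3'-diyl dipalmitate
Conditions: palmitoyl chloride (2.4 equiv), pyridine (5 equiv), 4-(dimethylamino)pyridine (0.1 equiv), CH2Cl2, 0 °C to rt, dark
Reagents that add atoms: palmitoyl chloride, CCCCCCCCCCCCCCCC(=O)Cl
Why: Nucleophile-catalysed O-acylation esterifies both secondary alcohols without breaking their C–O bonds, so configuration at C3 and C3' is retained, and the pyridine-buffered medium prevents ionisation of the allylic 3'-ester.

**Compound list**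
1 | pseudoionone, (3E,5E)-6,10-dimethylundeca-3,5,9-trien-2-one | CC(C)=CCC/C(C)=C/C=C/C(C)=O | starting material
2 | (R)-α-ionone | CC(=O)/C=C/[C@H]1C(C)=CCCC1(C)C | intermediate
3 | (R)-3-oxo-α-ionone | CC(=O)/C=C/[C@H]1C(C)=CC(=O)CC1(C)C | intermediate
4 | (4R)-4-[(1E)-3-hydroxy-3-methylpenta-1,4-dien-1-yl]-3,5,5-trimethylcyclohex-2-en-1-one (C9 epimers) | C=CC(C)(O)/C=C/[C@H]1C(C)=CC(=O)CC1(C)C | intermediate
5 | trans diol, (1R,4R)-4-[(1E)-3-hydroxy-3-methylpenta-1,4-dien-1-yl]-3,5,5-trimethylcyclohex-2-en-1-ol (C9 epimers) | C=CC(C)(O)/C=C/[C@H]1C(C)=C[C@H](O)CC1(C)C | intermediate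
6 | cis diol, (1S,4R)-4-[(1E)-3-hydroxy-3-methylpenta-1,4-dien-1-yl]-3,5,5-trimethylcyclohex-2-en-1-ol (C9 epimers) | C=CC(C)(O)/C=C/[C@H]1C(C)=C[C@@H](O)CC1(C)C | intermediate
7 | trans (3R,6R) ε-C15 triphenylphosphonium bromide | [Br-].c1ccccc1[P+](c1ccccc1)(c1ccccc1)C/C=C(C)/C=C/[C@H]1C(C)=C[C@H](O)CC1(C)C | intermediate
8 | cis (3S,6R) ε-C15 triphenylphosphonium bromide | [Br-].c1ccccc1[P+](c1ccccc1)(c1ccccc1)C/C=C(C)/C=C/[C@H]1C(C)=C[C@@H](O)CC1(C)C | intermediate
9 | (2E,4E,6E)-2,7-dimethylocta-2,4,6-trienedial | O=C/C(C)=C/C=C/C=C(C)/C=O | starting material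
10 | cis-C15 phosphorane (ylide of 8, not isolated) | c1ccccc1[P+](c1ccccc1)(c1ccccc1)[CH-]/C=C(C)/C=C/[C@H]1C(C)=C[C@@H](O)CC1(C)C | intermediate
11 | (3S,6R)-3-hydroxy-12'-apo-ε-caroten-12'-al | O=C/C(C)=C/C=C/C=C(C)/C=C/C=C(C)/C=C/[C@H]1C(C)=C[C@@H](O)CC1(C)C | intermediate
12 | (3R)-3-hydroxy-12'-apo-β-caroten-12'-al | O[C@@H]1CC(C)=C(/C=C/C(C)=C/C=C/C(C)=C/C=C/C=C(C)/C=O)C(C)(C)C1 | intermediate
13 | trans-C15 phosphorane (ylide of 7, not isolated) | c1ccccc1[P+](c1ccccc1)(c1ccccc1)[CH-]/C=C(C)/C=C/[C@H]1C(C)=C[C@H](O)CC1(C)C | intermediate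
14 | lutein, (3R,3'R,6'R)-β,ε-carotene-3,3'-diol | O[C@@H]1CC(C)=C(/C=C/C(C)=C/C=C/C(C)=C/C=C/C=C(C)/C=C/C=C(C)/C=C/[C@H]2C(C)=C[C@H](O)CC2(C)C)C(C)(C)C1 | intermediate
15 | helenien (lutein dipalmitate) | CCCCCCCCCCCCCCCC(=O)O[C@@H]1CC(C)=C(/C=C/C(C)=C/C=C/C(C)=C/C=C/C=C(C)/C=C/C=C(C)/C=C/[C@H]2C(C)=C[C@H](OC(=O)CCCCCCCCCCCCCCC)CC2(C)C)C(C)(C)C1 | target

**Totals**
Total step count: 10.
Longest linear sequence: 9 (steps 1, 2, 3, 4, 6, 7, 8, 9, 10).

**Three steps most likely to fail**

Step 1, the enantioselective cyclisation. The dienone carbonyl may tie up the acid, the ee may be modest, or the product may drift to β-ionone.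
- The fallback gives up asymmetric catalysis in favour of a racemic ring closure followed by resolution. It sets out from 1 and comes back at 2.
- 85% H3PO4 in toluene at 35 °C closes 1 to racemic α-ionone F1.
- F1 is split by simulated-moving-bed chromatography on cellulose tris(3,5-dimethylphenylcarbamate) into 2 and (S)-α-ionone F2, which is set aside.

Step 8, the ε to β shift on the C25 polyenal. The aldehyde may undergo vinylogous self-condensation, or C3–OH may be lost by elimination.

Step 5, salt formation next to the acid-labile ring allylic alcohol. The risks are C3 epimerisation, substitution or dehydration. Step 6 shares this risk.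
- The fallback makes the salt before the allylic alcohol exists and reduces last. It sets out from 4 and comes back at 14.
- 4 with Ph3P·HBr in CH2Cl2 gives the 3-oxo-ε-C15 triphenylphosphonium bromide F3.
- In 1,2-epoxybutane/EtOH at reflux, a neutral proton scavenger that spares the acidic C6' centre, F3 forms the 3-oxo-C15 phosphorane F4.
- F4 condenses with 12 to give (3R,6'R)-3-hydroxy-β,ε-caroten-3'-one F5.
- NaBH4/CeCl3·7H2O in MeOH/THF reduces F5 to 14 together with 3'-epilutein F6, which is removed by chromatography and crystallisation.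

**Further compounds**
F1 | step 1 | racemic α-ionone | CC(=O)/C=C/C1C(C)=CCCC1(C)C
F2 | step 1 | (S)-α-ionone | CC(=O)/C=C/[C@@H]1C(C)=CCCC1(C)C
F3 | step 5 | (6R)-3-oxo-ε-C15 triphenylphosphonium bromide | [Br-].c1ccccc1[P+](c1ccccc1)(c1ccccc1)C/C=C(C)/C=C/[C@H]1C(C)=CC(=O)CC1(C)C
F4 | step 5 | 3-oxo-C15 phosphorane | c1ccccc1[P+](c1ccccc1)(c1ccccc1)[CH-]/C=C(C)/C=C/[C@H]1C(C)=CC(=O)CC1(C)C
F5 | step 5 | (3R,6'R)-3-hydroxy-β,ε-caroten-3'-one | O[C@@H]1CC(C)=C(/C=C/C(C)=C/C=C/C(C)=C/C=C/C=C(C)/C=C/C=C(C)/C=C/[C@H]2C(C)=CC(=O)CC2(C)C)C(C)(C)C1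
F6 | step 5 | 3'-epilutein, (3R,3'S,6'R)-β,ε-carotene-3,3'-diol | O[C@@H]1CC(C)=C(/C=C/C(C)=C/C=C/C(C)=C/C=C/C=C(C)/C=C/C=C(C)/C=C/[C@H]2C(C)=C[C@@H](O)CC2(C)C)C(C)(C)C1
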